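**Retrosynthetic overview**
1. Target 16 ⇐ bis-silyl ether 15 (desilylation of the ring-B catechol only).
2. 15 ⇐ open-chain 9-hydroxy-3,5,7-trioxo ester 12. In one flask the carbinol oxygen closes onto C-5 (ring C, a dihydropyranone), then the tert-butyl β-keto ester gives an acylketene that closes onto the pyranone C-5 (ring A). Ring C forms before ring A, both in step 7; O-1 is bonded to C-8a before ring A exists, which fixes the 6-prenyl pattern.
3. 12 ⇐ Claisen union of (S)-β-hydroxy ester 6 (C-2, C-3, C-4 and ring B) with the trianion of prenylated triketide ester 11 (all six ring-A carbons).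
4. 6 ⇐ aldehyde 4 by catalytic asymmetric acetate Mukaiyama aldol (sets the only stereocentre); 4 ⇐ bromocatechol aldehyde 1 (silylation, Stille prenylation); 11 ⇐ tert-butyl acetoacetate 7 (C-prenylation, dianion acetylation).

Abbreviations: TBS = tert-butyldimethylsilyl; prenyl = 3-methylbut-2-en-1-yl; ArB = 3,4-bis(TBS-oxy)-5-prenylphenyl.

Assumption: 1 is bought (otherwise one step from 5-bromovanillin with AlCl3/pyridine); in step 3 the catalyst antipode that gives Si-face attack is used and the (S) assignment is confirmed by Mosher analysis on the first run.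

**Step 1**
Reactants: 1 3-bromo-4,5-dihydroxybenzaldehyde
Product: 2 3-bromo-4,5-bis(tert-butyldimethylsilyloxy)benzaldehyde
Conditions: TBSCl (2.5 equiv), imidazole (5 equiv), DMAP (5 mol %), DMF, 23 °C
Reagents that add atoms: tert-butyldimethylsilyl chloride (TBSCl), CC(C)(C)[Si](C)(C)Cl
Why: Standard phenol silylation of both catechol hydroxyls; the aldehyde and aryl bromide are inert, and aryl TBS ethers survive the later Lewis-acid, amide-base and thermal steps yet come off with mild fluoride.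

**Step 2**
Reactants: 2 3-bromo-4,5-bis(tert-butyldimethylsilyloxy)benzaldehyde; 3 tributyl(3-methylbut-2-en-1-yl)stannane
Product: 4 3,4-bis(tert-butyldimethylsilyloxy)-5-(3-methylbut-2-en-1-yl)benzaldehyde
Conditions: Pd(PPh3)4 (5 mol %), toluene, 105 °C
Reagents that add atoms: none
Why: Migita–Kosugi–Stille coupling; transmetalation at the unsubstituted α-carbon of the prenylstannane gives the linear prenyl arene, and the neutral, fluoride-free conditions keep the aryl silyl ethers and the free aldehyde.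

**Step 3**
Reactants: 4 3,4-bis(tert-butyldimethylsilyloxy)-5-(3-methylbut-2-en-1-yl)benzaldehyde; 5 1-(tert-butyldimethylsilyloxy)-1-methoxyethene
Product: 6 methyl (3S)-3-[3,4-bis(tert-butyldimethylsilyloxy)-5-(3-methylbut-2-en-1-yl)phenyl]-3-hydroxypropanoate
Conditions: SiCl4 (1.2 equiv), binaphthyldiamine-derived chiral bisphosphoramide (2 mol %), i-Pr2NEt (5 mol %), CH2Cl2, −78 °C; then sat. aq NaHCO3
Reagents that add atoms: none
Why: Lewis-base-activated Mukaiyama aldol (Denmark type); the chiral phosphoramide-bound trichlorosilyl cation binds the aldehyde and the acetate ketene acetal adds to its Si face, giving the (S)-carbinol that becomes C-2 of the flavanone, and this C–O bond is never broken afterwards.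

**Step 4**
Reactants: 7 tert-butyl acetoacetate; 8 1-bromo-3-methylbut-2-ene (prenyl bromide)
Product: 9 tert-butyl 2-acetyl-5-methylhex-4-enoate
Conditions: NaH (1.05 equiv), THF, 0 °C; then 8 (1.0 equiv), 0 → 23 °C
Reagents that add atoms: none
Why: Acetoacetic ester C-alkylation (SN2 at the primary allylic bromide) places the prenyl group on the carbon that becomes C-6 of ring A.

**Step 5**
Reactants: 9 tert-butyl 2-acetyl-5-methylhex-4-enoate; 10 N-methoxy-N-methylacetamide
Product: 11 tert-butyl 2-(3-methylbut-2-en-1-yl)-3,5-dioxohexanoate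
Conditions: LDA (2.1 equiv), THF, −78 → 0 °C; then 10, −78 → 0 °C; aq NH4Cl
Reagents that add atoms: none
Why: Huckin–Weiler dianion chemistry; the γ-carbanion is the most nucleophilic site and is acylated once by the Weinreb amide, whose stable tetrahedral adduct prevents over-addition.

**Step 6**
Reactants: 6 methyl (3S)-3-[3,4-bis(tert-butyldimethylsilyloxy)-5-(3-methylbut-2-en-1-yl)phenyl]-3-hydroxypropanoate; 11 tert-butyl 2-(3-methylbut-2-en-1-yl)-3,5-dioxohexanoate
Product: 12 tert-butyl (9S)-9-[3,4-bis(tert-butyldimethylsilyloxy)-5-(3-methylbut-2-en-1-yl)phenyl]-9-hydroxy-2-(3-methylbut-2-en-1-yl)-3,5,7-trioxononanoate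
Conditions: 11 (2.5 equiv), LDA (7.6 equiv), THF, 0 °C; add lithium alkoxide of 6 (LDA 1.0 equiv, −78 °C); −78 → −20 °C; AcOH, −78 °C; pH 5 work-up
Reagents that add atoms: none
Why: Harris-type polyanion Claisen acylation; the terminal CH2⁻ of the trianion attacks the methyl ester, the substrate is protected in situ as its lithium alkoxide (as in acylations of β-hydroxy esters with excess ester enolate), the product polyanion resists further attack and the carbinol centre is not touched.

**Step 7**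
Reactants: 12 tert-butyl (9S)-9-[3,4-bis(tert-butyldimethylsilyloxy)-5-(3-methylbut-2-en-1-yl)phenyl]-9-hydroxy-2-(3-methylbut-2-en-1-yl)-3,5,7-trioxononanoate
Product: 15 (2S)-2-[3,4-bis(tert-butyldimethylsilyloxy)-5-(3-methylbut-2-en-1-yl)phenyl]-5,7-dihydroxy-6-(3-methylbut-2-en-1-yl)chroman-4-one, via dihydropyranone tert-butyl ester 13 (not isolated), via α-prenyl acylketene 14 (not isolated)
Conditions: CSA (5 mol %), 4 Å MS, toluene (5 mM), 0 → 23 °C, 1 h; then solid NaHCO3 (20 mol %), 110 °C, 4 h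
Reagents that add atoms: none
Why: Proposed new method: at 23 °C the C-9 hydroxyl adds to the C-5 ketone and the hemiketal dehydrates to the 2,3-dihydro-4H-pyran-4-one 13 (the classical acid-catalysed cyclodehydration of δ-hydroxy-1,3-diketones, which retains configuration because the carbinol C–O bond stays intact and which blocks the competing 2-pyranone, 4-pyranone and aldol closures), then at 110 °C the tert-butyl β-keto ester loses tert-butanol to acylketene 14, whose enol form is a dienylketene (C=C=O, enol C=C, pyranone C=C) that closes by 6π-electrocyclisation onto the nucleophilic pyranone C-5 and enolises to the phloroglucinol ring; the closest known reactions are thermal acylketene generation from tert-butyl β-keto esters, the dienylketene electrocyclisation that ends the Danheiser benzannulation, and the Harris-type Claisen cyclisation of 3,5,7-triketo esters to acylphloroglucinols.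

**Step 8**
Reactants: 15 (2S)-2-[3,4-bis(tert-butyldimethylsilyloxy)-5-(3-methylbut-2-en-1-yl)phenyl]-5,7-dihydroxy-6-(3-methylbut-2-en-1-yl)chroman-4-one
Product: 16 (2S)-2-[3,4-dihydroxy-5-(3-methylbut-2-en-1-yl)phenyl]-5,7-dihydroxy-6-(3-methylbut-2-en-1-yl)chroman-4-one
Conditions: KHF2 (4 equiv), MeOH, 23 °C
Reagents that add atoms: none
Why: Fluoride cleavage of phenolic TBS ethers under slightly acidic conditions, so there is no base to open the 5-hydroxyflavanone (no retro-oxa-Michael racemisation) and no strong acid to cyclise the prenyl groups onto the neighbouring phenols.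

**Compound list**
1 | 3-bromo-4,5-dihydroxybenzaldehyde | O=Cc1cc(O)c(O)c(Br)c1 | starting material
2 | 3-bromo-4,5-bis(tert-butyldimethylsilyloxy)benzaldehyde | O=Cc1cc(O[Si](C)(C)C(C)(C)C)c(O[Si](C)(C)C(C)(C)C)c(Br)c1 | intermediate
3 | tributyl(3-methylbut-2-en-1-yl)stannane | CCCC[Sn](CCCC)(CCCC)CC=C(C)C | starting material
4 | 3,4-bis(tert-butyldimethylsilyloxy)-5-(3-methylbut-2-en-1-yl)benzaldehyde | O=Cc1cc(O[Si](C)(C)C(C)(C)C)c(O[Si](C)(C)C(C)(C)C)c(CC=C(C)C)c1 | intermediate
5 | 1-(tert-butyldimethylsilyloxy)-1-methoxyethene | C=C(OC)O[Si](C)(C)C(C)(C)C | starting material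
6 | methyl (3S)-3-ArB-3-hydroxypropanoate | COC(=O)C[C@H](O)c1cc(CC=C(C)C)c(O[Si](C)(C)C(C)(C)C)c(O[Si](C)(C)C(C)(C)C)c1 | intermediate
7 | tert-butyl acetoacetate | CC(=O)CC(=O)OC(C)(C)C | starting material
8 | 1-bromo-3-methylbut-2-ene | CC(C)=CCBr | starting material
9 | tert-butyl 2-acetyl-5-methylhex-4-enoate (racemic) | CC(=O)C(CC=C(C)C)C(=O)OC(C)(C)C | intermediate
10 | N-methoxy-N-methylacetamide | CC(=O)N(C)OC | starting material
11 | tert-butyl 2-(3-methylbut-2-en-1-yl)-3,5-dioxohexanoate (racemic, enol tautomers) | CC(=O)CC(=O)C(CC=C(C)C)C(=O)OC(C)(C)C | intermediate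
12 | tert-butyl (9S)-9-ArB-9-hydroxy-2-(3-methylbut-2-en-1-yl)-3,5,7-trioxononanoate (C-2 epimers and enol tautomers) | CC(C)=CCC(C(=O)OC(C)(C)C)C(=O)CC(=O)CC(=O)C[C@H](O)c1cc(CC=C(C)C)c(O[Si](C)(C)C(C)(C)C)c(O[Si](C)(C)C(C)(C)C)c1 | intermediate
13 | tert-butyl 2-(3-methylbut-2-en-1-yl)-3-oxo-4-[(2S)-2-ArB-4-oxo-3,4-dihydro-2H-pyran-6-yl]butanoate | CC(C)=CCC(C(=O)OC(C)(C)C)C(=O)CC1=CC(=O)C[C@@H](c2cc(CC=C(C)C)c(O[Si](C)(C)C(C)(C)C)c(O[Si](C)(C)C(C)(C)C)c2)O1 | intermediate
14 | (2S)-2-ArB-6-[6-methyl-2-oxo-3-(oxomethylidene)hept-5-en-1-yl]-2,3-dihydro-4H-pyran-4-one (acylketene) | CC(C)=CCC(=C=O)C(=O)CC1=CC(=O)C[C@@H](c2cc(CC=C(C)C)c(O[Si](C)(C)C(C)(C)C)c(O[Si](C)(C)C(C)(C)C)c2)O1 | intermediate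
15 | (2S)-2-ArB-5,7-dihydroxy-6-(3-methylbut-2-en-1-yl)chroman-4-one | CC(C)=CCc1cc([C@@H]2CC(=O)c3c(cc(O)c(CC=C(C)C)c3O)O2)cc(O[Si](C)(C)C(C)(C)C)c1O[Si](C)(C)C(C)(C)C | intermediate
16 | (2S)-2-[3,4-dihydroxy-5-(3-methylbut-2-en-1-yl)phenyl]-5,7-dihydroxy-6-(3-methylbut-2-en-1-yl)chroman-4-one | CC(C)=CCc1cc([C@@H]2CC(=O)c3c(cc(O)c(CC=C(C)C)c3O)O2)cc(O)c1O | target

**Totals**
Total step count: 8. Longest linear sequence: 6 (steps 1, 2, 3, 6, 7, 8).

**Steps most likely to fail**

Step 7. The acylketene may form too slowly from the α-substituted tert-butyl ester, or form before ring C is closed, which would give a 2-pyranone. The fallback swaps the ester for a dioxinone, which releases the same ketene by retro-[4+2] at about 105 °C and is inert to the acid stage. It sets out from 9 (with 6 as partner) and comes back at ketene 14, hence 15. Heating 9 with a large excess of acetone (xylene, 135 °C, sealed vessel) traps the ketene as 2,2,6-trimethyl-5-(3-methylbut-2-en-1-yl)-4H-1,3-dioxin-4-one F1. Lateral lithiation (LiHMDS, 2 equiv, −78 °C) and acetylation with acetyl chloride gives 2,2-dimethyl-5-(3-methylbut-2-en-1-yl)-6-(2-oxopropyl)-4H-1,3-dioxin-4-one F2. Its dianion (LDA) is acylated by the lithium alkoxide of 6 to 6-[(6S)-6-ArB-6-hydroxy-2,4-dioxohexyl]-2,2-dimethyl-5-(3-methylbut-2-en-1-yl)-4H-1,3-dioxin-4-one F3. CSA at 23 °C closes the dihydropyranone to 6-{[(2S)-2-ArB-4-oxo-3,4-dihydro-2H-pyran-6-yl]methyl}-2,2-dimethyl-5-(3-methylbut-2-en-1-yl)-4H-1,3-dioxin-4-one F4, which is not isolated and at 105 °C loses acetone to give 14 and then 15.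

Step 6. The trianion may deprotonate the ester of 6 instead of acylating it. The fallback uses a far more electrophilic acyl donor that also sets the stereocentre by auxiliary control. It sets out from 4 and comes back at 12. Aldol of 4 with the chlorotitanium enolate of (R)-3-acetyl-4-isopropylthiazolidine-2-thione (TiCl4, i-Pr2NEt, CH2Cl2, −78 °C; auxiliary antipode chosen for the (S)-carbinol) gives, after chromatographic removal of the minor diastereomer, (4R)-3-[(3S)-3-ArB-3-hydroxypropanoyl]-4-isopropyl-1,3-thiazolidine-2-thione F5. The trianion of 11 displaces the thiazolidinethione at −78 °C, faster than proton transfer, to give 12.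

Step 2. The hindered ortho-silyloxy bromide may couple sluggishly with the prenylstannane or give some branched (1,1-dimethylallyl) product. The fallback installs an allyl group and converts it into prenyl by metathesis. It sets out from 2 and comes back at 4. Stille coupling of 2 with allyltributylstannane (Pd(PPh3)4, toluene, 100 °C; no regiochemical ambiguity) gives 3-allyl-4,5-bis(tert-butyldimethylsilyloxy)benzaldehyde F6. Cross-metathesis with 2-methylbut-2-ene (Grubbs second-generation catalyst, CH2Cl2, 40 °C) gives 4.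

**Further compounds**
F1 | step 7 | 2,2,6-trimethyl-5-(3-methylbut-2-en-1-yl)-4H-1,3-dioxin-4-one | CC1=C(CC=C(C)C)C(=O)OC(C)(C)O1
F2 | step 7 | 2,2-dimethyl-5-(3-methylbut-2-en-1-yl)-6-(2-oxopropyl)-4H-1,3-dioxin-4-one | CC(=O)CC1=C(CC=C(C)C)C(=O)OC(C)(C)O1
F3 | step 7 | 6-[(6S)-6-ArB-6-hydroxy-2,4-dioxohexyl]-2,2-dimethyl-5-(3-methylbut-2-en-1-yl)-4H-1,3-dioxin-4-one | CC(C)=CCC1=C(CC(=O)CC(=O)C[C@H](O)c2cc(CC=C(C)C)c(O[Si](C)(C)C(C)(C)C)c(O[Si](C)(C)C(C)(C)C)c2)OC(C)(C)OC1=O
F4 | step 7 | 6-{[(2S)-2-ArB-4-oxo-3,4-dihydro-2H-pyran-6-yl]methyl}-2,2-dimethyl-5-(3-methylbut-2-en-1-yl)-4H-1,3-dioxin-4-one | CC(C)=CCC1=C(CC2=CC(=O)C[C@@H](c3cc(CC=C(C)C)c(O[Si](C)(C)C(C)(C)C)c(O[Si](C)(C)C(C)(C)C)c3)O2)OC(C)(C)OC1=O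
F5 | step 6 | (4R)-3-[(3S)-3-ArB-3-hydroxypropanoyl]-4-isopropyl-1,3-thiazolidine-2-thione | CC(C)[C@@H]1CSC(=S)N1C(=O)C[C@H](O)c1cc(CC=C(C)C)c(O[Si](C)(C)C(C)(C)C)c(O[Si](C)(C)C(C)(C)C)c1
F6 | step 2 | 3-allyl-4,5-bis(tert-butyldimethylsilyloxy)benzaldehyde | O=Cc1cc(O[Si](C)(C)C(C)(C)C)c(O[Si](C)(C)C(C)(C)C)c(CC=C)c1
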